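**Assumption:** the target SMILES has no stereocentres or stereogenic double bonds (the molecule is achiral), so there is no configuration to set; the route delivers the single constitution shown.

## Retrosynthetic overview

1. Mururin C (18) ← global O-debenzylation of tri-O-benzyl aldehyde 17 ← C3 formylation (Vilsmeier–Haack) of 2-arylbenzofuran 16.
2. 16 ← Pd/Cu alkynylation–heteroannulation joining iodophenol 7 (benzofuran benzo ring plus side chain) and arylalkyne 15 (the 2-aryl ring plus both furan carbons).
3. 7 ← 4-iodophenol + allyl alcohol: B-alkyl Suzuki, then ortho-bromination/Cu-methoxylation, then ortho-iodination.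
4. 15 ← catechol: mono-methylation, para-bromination, ortho-formylation/Dakin (third oxygen), benzylation, Sonogashira with TMS-acetylene.
5. Ring order: both benzene rings come from the starting arenes; the furan ring is the only ring built, and it is formed in the fragment-joining step.

## Route

**Branch A: iodophenol 7**

Step 1
Reactants: 1 allyl alcohol
Product: 2 allyl benzyl ether
Conditions: NaH, BnBr, cat. TBAI, THF, 0 °C → rt
Reagents that add atoms: benzyl bromide, BrCc1ccccc1
Why: Williamson etherification of a primary alkoxide with a reactive benzylic halide; the benzyl ether survives every later step until the final deprotection.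

Step 2
Reactants: 2 allyl benzyl ether; 3 4-iodophenol
Product: 4 4-[3-(benzyloxy)propyl]phenol
Conditions: 2, 9-BBN, THF, 0 °C → rt; then 3, PdCl2(dppf) (3 mol %), aq. K3PO4 (3–4 equiv), DMF, 60 °C
Reagents that add atoms: none (9-BBN adds only H; boron is lost)
Why: anti-Markovnikov hydroboration gives the primary alkylborane, which undergoes B-alkyl Suzuki–Miyaura coupling with the aryl iodide; excess base accommodates the free phenol.

Step 3
Reactants: 4 4-[3-(benzyloxy)propyl]phenol
Product: 5 4-[3-(benzyloxy)propyl]-2-bromophenol
Conditions: NBS (1.0 equiv), p-TsOH (10 mol %), MeOH, rt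
Reagents that add atoms: N-bromosuccinimide, O=C1CCC(=O)N1Br
Why: electrophilic aromatic bromination of a para-blocked phenol goes ortho to OH, and these conditions stop at mono-bromination; the benzyl ring is unactivated.

Step 4
Reactants: 5 4-[3-(benzyloxy)propyl]-2-bromophenol
Product: 6 4-[3-(benzyloxy)propyl]-2-methoxyphenol
Conditions: NaOMe (5 equiv, 25 % in MeOH), CuI (15 mol %), DMF, 110 °C; acidic work-up
Reagents that add atoms: sodium methoxide, [Na+].[O-]C
Why: Ullmann-type Cu-catalysed methoxylation of an ortho-bromophenol (the 2-bromo-4-methylphenol → creosol type of transformation); the benzyl ether is inert to methoxide.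

Step 5
Reactants: 6 4-[3-(benzyloxy)propyl]-2-methoxyphenol
Product: 7 4-[3-(benzyloxy)propyl]-2-iodo-6-methoxyphenol
Conditions: NIS (1.05 equiv), p-TsOH (10 mol %), MeCN, 0 °C → rt
Reagents that add atoms: N-iodosuccinimide, O=C1CCC(=O)N1I
Why: electrophilic iodination is directed by the free OH to its only open ortho position (C6), as in eugenol and dihydroferulate iodinations.

**Branch B: arylalkyne 15**

Step 6
Reactants: 8 catechol
Product: 9 2-methoxyphenol (guaiacol)
Conditions: MeI (0.9 equiv), K2CO3 (1 equiv), acetone, reflux; separate from veratrole and recovered catechol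
Reagents that add atoms: iodomethane, CI
Why: Williamson mono-O-methylation; substoichiometric MeI limits bis-methylation and the three components separate easily by extraction and distillation.

Step 7
Reactants: 9 2-methoxyphenol
Product: 10 4-bromo-2-methoxyphenol
Conditions: NBS (1.0 equiv), MeCN, 0 °C → rt
Reagents that add atoms: N-bromosuccinimide, O=C1CCC(=O)N1Br
Why: electrophilic bromination occurs para to the stronger donor (OH), giving 4-bromoguaiacol.

Step 8
Reactants: 10 4-bromo-2-methoxyphenol
Product: 11 5-bromo-2-hydroxy-3-methoxybenzaldehyde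
Conditions: MgCl2 (2 equiv), Et3N (4 equiv), (CH2O)n (6 equiv), MeCN, reflux
Reagents that add atoms: paraformaldehyde (as formaldehyde, C=O)
Why: Mg-phenoxide-directed ortho-formylation (Casnati–Skattebøl) is strictly ortho to OH, and only one ortho position is free; bromophenols are good substrates.

Step 9
Reactants: 11 5-bromo-2-hydroxy-3-methoxybenzaldehyde
Product: 12 5-bromo-3-methoxybenzene-1,2-diol
Conditions: 30 % H2O2, aq. NaOH, THF/H2O, 0 °C → rt, N2; then HCl
Reagents that add atoms: hydrogen peroxide, OO
Why: Dakin oxidation of an ortho-hydroxybenzaldehyde (aryl migration, then formate hydrolysis) converts CHO to OH, as in the o-vanillin → 3-methoxycatechol preparation.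

Step 10
Reactants: 12 5-bromo-3-methoxybenzene-1,2-diol
Product: 13 1,2-bis(benzyloxy)-5-bromo-3-methoxybenzene
Conditions: BnBr (2.3 equiv), K2CO3, DMF, 60 °C, N2
Reagents that add atoms: benzyl bromide, BrCc1ccccc1
Why: double Williamson benzylation masks the air-sensitive catechol with groups stable to Pd/Cu, fluoride and POCl3/DMF.

Step 11
Reactants: 13 1,2-bis(benzyloxy)-5-bromo-3-methoxybenzene; 14 trimethylsilylacetylene
Product: 15 {[3,4-bis(benzyloxy)-5-methoxyphenyl]ethynyl}trimethylsilane
Conditions: PdCl2(PPh3)2 (5 mol %), CuI (10 mol %), Et3N/DMF, 80 °C, sealed tube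
Reagents that add atoms: none
Why: Sonogashira coupling of the aryl bromide (as for 5-bromo-1,2,3-trimethoxybenzene); the TMS cap prevents double coupling and Glaser dimerisation.

**Fragment union and endgame**

Step 12
Reactants: 7 4-[3-(benzyloxy)propyl]-2-iodo-6-methoxyphenol; 15 {[3,4-bis(benzyloxy)-5-methoxyphenyl]ethynyl}trimethylsilane
Product: 16 2-[3,4-bis(benzyloxy)-5-methoxyphenyl]-5-[3-(benzyloxy)propyl]-7-methoxy-1-benzofuran
Conditions: PdCl2(PPh3)2 (5 mol %), CuI (10 mol %), TBAF (1.5 equiv), Et3N, DMF, Ar, rt → 70 °C
Reagents that add atoms: none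
Why: fluoride releases the terminal alkyne slowly in situ (sila-Sonogashira), it couples with the ortho-iodophenol, and the resulting ortho-alkynylphenoxide closes 5-endo-dig to the 2-arylbenzofuran (Sonogashira/heteroannulation cascade).

Step 13
Reactants: 16 (benzofuran from Step 12)
Product: 17 2-[3,4-bis(benzyloxy)-5-methoxyphenyl]-5-[3-(benzyloxy)propyl]-7-methoxy-1-benzofuran-3-carbaldehyde
Conditions: POCl3 (3 equiv), DMF, 0 → 70 °C; then aq. NaOAc
Reagents that add atoms: N,N-dimethylformamide, CN(C)C=O (formyl carbon); water, O (carbonyl oxygen on iminium hydrolysis)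
Why: Vilsmeier–Haack formylation attacks C3, the enol-ether β-carbon of the 2-arylbenzofuran; the competing aryl positions are ortho to the biaryl bond and more hindered, and no free OH is present.

Step 14
Reactants: 17 (aldehyde from Step 13)
Product: 18 Mururin C, 2-(3,4-dihydroxy-5-methoxyphenyl)-5-(3-hydroxypropyl)-7-methoxy-1-benzofuran-3-carbaldehyde
Conditions: BCl3 (1 M in CH2Cl2, 9 equiv), pentamethylbenzene (9 equiv), CH2Cl2, −78 → −30 °C; quench CHCl3/MeOH at −78 °C
Reagents that add atoms: none
Why: Lewis-acid debenzylation with a non-basic cation scavenger cleaves the two aryl and one alkyl benzyl ethers at low temperature, leaving both aryl methyl ethers and the aldehyde intact.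

## Compound list

1 | allyl alcohol | C=CCO | starting material
2 | allyl benzyl ether | C=CCOCc1ccccc1 | intermediate
3 | 4-iodophenol | Oc1ccc(I)cc1 | starting material
4 | 4-[3-(benzyloxy)propyl]phenol | Oc1ccc(CCCOCc2ccccc2)cc1 | intermediate
5 | 4-[3-(benzyloxy)propyl]-2-bromophenol | Oc1ccc(CCCOCc2ccccc2)cc1Br | intermediate
6 | 4-[3-(benzyloxy)propyl]-2-methoxyphenol | COc1cc(CCCOCc2ccccc2)ccc1O | intermediate
7 | 4-[3-(benzyloxy)propyl]-2-iodo-6-methoxyphenol | COc1cc(CCCOCc2ccccc2)cc(I)c1O | intermediate
8 | catechol | Oc1ccccc1O | starting material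
9 | 2-methoxyphenol | COc1ccccc1O | intermediate
10 | 4-bromo-2-methoxyphenol | COc1cc(Br)ccc1O | intermediate
11 | 5-bromo-2-hydroxy-3-methoxybenzaldehyde | COc1cc(Br)cc(C=O)c1O | intermediate
12 | 5-bromo-3-methoxybenzene-1,2-diol | COc1cc(Br)cc(O)c1O | intermediate
13 | 1,2-bis(benzyloxy)-5-bromo-3-methoxybenzene | COc1cc(Br)cc(OCc2ccccc2)c1OCc1ccccc1 | intermediate
14 | trimethylsilylacetylene | C#C[Si](C)(C)C | starting material
15 | {[3,4-bis(benzyloxy)-5-methoxyphenyl]ethynyl}trimethylsilane | COc1cc(C#C[Si](C)(C)C)cc(OCc2ccccc2)c1OCc1ccccc1 | intermediate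
16 | 2-[3,4-bis(benzyloxy)-5-methoxyphenyl]-5-[3-(benzyloxy)propyl]-7-methoxy-1-benzofuran | COc1cc(-c2cc3cc(CCCOCc4ccccc4)cc(OC)c3o2)cc(OCc2ccccc2)c1OCc1ccccc1 | intermediate
17 | 2-[3,4-bis(benzyloxy)-5-methoxyphenyl]-5-[3-(benzyloxy)propyl]-7-methoxy-1-benzofuran-3-carbaldehyde | COc1cc(-c2oc3c(OC)cc(CCCOCc4ccccc4)cc3c2C=O)cc(OCc2ccccc2)c1OCc1ccccc1 | intermediate
18 | Mururin C | COc1cc(-c2oc3c(OC)cc(CCCO)cc3c2C=O)cc(O)c1O | target

## Summary

Total step count: 14

Longest linear sequence: 9 steps (catechol 8 → 18 via Steps 6–14); the other branch (allyl alcohol 1 → 18 via Steps 1–5 and 12–14) is 8 steps.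

Three steps most likely to fail, with fallbacks:

1. **Step 13 (Vilsmeier formylation).** Risk: competing attack on the electron-rich aryl ring or at C4/C6 of the benzofuran. Fallback: fix the position by ring construction. Acetylate 7 so the Sonogashira stops at the diarylalkyne, remove the acetate, cyclise with I2/NaHCO3 to the 3-iodobenzofuran, then iPrMgCl·LiCl/DMF to install CHO. All benzyl ethers tolerate this.

2. **Step 14 (global BCl3 debenzylation).** Risk: slow cleavage of the primary alkyl benzyl ether, or demethylation of the OMe next to the freed catechol on warming. Fallback: change the protecting-group logic to acid-labile groups. Use MOM ethers on the catechol (Step 10) and on the side-chain alcohol (Step 1), introduce the aldehyde by the 3-iodobenzofuran/Mg–DMF sequence instead of POCl3, and unmask with HCl/MeOH.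

3. **Step 4 (Cu-catalysed methoxylation of the bromophenol).** Risk: hydrodebromination or incomplete conversion. Fallback: skip the bromination/methoxylation pair. Couple the 9-BBN adduct of 2 directly with 4-bromo-2-methoxyphenol (10, already made in the other branch) by B-alkyl Suzuki to give 6, then iodinate as in Step 5.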